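The route rests on the spiro carbon C5 (spiro[4.5]decane numbering), which joins the cyclopentane carbinol C1, the chain-bearing C6 and the methyl carbinol C10 of the cyclohexane. C1 and C6 are traced back to ketones and C10 to the inner carbon of a terminal alkyne, so one enantioselective enolate–alkyne (Conia-ene) closure of a 2-(hex-5-ynoyl)cyclopentanone forms the C5–C10 bond, the six-membered ring and the quaternary stereocentre. The precursor carries a methoxycarbonyl spectator on the other α-carbon (future C2); it lets the two ketones of the spiro diketone be told apart and is removed once C6 is an enol triflate. The side chain is grown late from a C2 butenolide.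

Key step: step 2

Remarks on the chemistry:
- Positions are cited in spiro[4.5]decane numbering (C1–C4 five-membered ring, C5 spiro, C6–C10 six-membered ring). TBS = tert-butyldimethylsilyl, TMS = trimethylsilyl, Tf = CF3SO2.
- The enantiomer of DTBM-SEGPHOS that gives the drawn spiro centre is used in step 2.
- The ester-free spiro diketone with this spatial arrangement would be (R). The descriptor at C5 reads S in 5–14 and R in 15–23, and C6 reads S in 14–16, only because neighbour ranks change; no centre is inverted.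
- The methylene is hydrated only after C6 is an enol triflate, and without hydride. An epoxide/hydride sequence would reduce the ketones, and a tertiary β-hydroxy 1,3-diketone is prone to retro-aldol cleavage.

Step 1
Reactants: 1 methyl 2-oxocyclopentane-1-carboxylate; 2 hex-5-ynoic acid
Product: 4 methyl 3-(hex-5-ynoyl)-2-oxocyclopentane-1-carboxylate, via hex-5-ynoyl imidazole 3 (not isolated)
Conditions: 2, CDI, THF, rt; added to the dianion of 1 (2.3 equiv; NaH then n-BuLi, THF, 0 °C) at −78 → 0 °C; 1 M HCl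
Reagents that add atoms: none
Why: The β-keto ester dianion reacts at its more basic γ-carbon (C3) with the acylimidazole in a Claisen-type C-acylation, the excess dianion absorbs the acidic proton of the product, and both α-centres of the product are configurationally labile.

Step 2
Reactants: 4 methyl 3-(hex-5-ynoyl)-2-oxocyclopentane-1-carboxylate
Product: 5 methyl (5S)-10-methylidene-1,6-dioxospiro[4.5]decane-2-carboxylate (C2 epimers interconvert)
Conditions: (DTBM-SEGPHOS)Pd(OTf)2 (10 mol%, ligand enantiomer selected for the (5S) product), Yb(OTf)3 (20 mol%), AcOH (10 equiv), Et2O, rt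
Reagents that add atoms: none
Why: Proposed new method: the chiral palladium enolate of the 1,3-diketone unit (the β-keto ester carbon cannot reach the alkyne) adds through its central carbon to the Lewis-acid-activated alkyne, and acetic acid protonates the alkenyl–palladium bond to release the exocyclic methylene and the catalyst. The closest known reactions are the (DTBM-SEGPHOS)Pd(OTf)2/Yb(OTf)3 enantioselective Conia-ene cyclisation of α-alkynyl β-dicarbonyls to five-membered rings and In(NTf2)3- or Ph3PAuCl/AgOTf-catalysed 6-exo-dig Conia-ene closures in which the ketone lies in the new ring. The cyclohexanone ring closes 6-exo-dig by forming the C5–C10 bond. The quaternary spiro centre C5 is set by the bisphosphine on palladium, which shields one face of the planar diketonate. The step needs C- over O-cyclisation and 6-exo over 7-endo attack, secured by the soft carbon terminus of the chelated enolate and by the terminal alkyne, whose inner carbon alone is within reach; the product cannot enolise at C5 and so cannot racemise.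

Step 3
Reactants: 5 methyl (5S)-10-methylidene-1,6-dioxospiro[4.5]decane-2-carboxylate
Product: 6 methyl (5S)-10-methylidene-1-oxo-6-(trifluoromethanesulfonyloxy)spiro[4.5]dec-6-ene-2-carboxylate (C2 epimers interconvert)
Conditions: LiN(SiMe3)2 (2.2 equiv), THF, −78 °C; PhNTf2 (1.05 equiv), −78 → 0 °C; 1 M HCl
Reagents that add atoms: N-phenylbis(trifluoromethanesulfonimide), O=S(=O)(N(c1ccccc1)S(=O)(=O)C(F)(F)F)C(F)(F)F
Why: The first equivalent of base turns the β-keto ester into its stabilised enolate and thereby blocks C2, the second removes a C7 proton (the only ketone α-proton left), and only the more reactive cyclohexanone enolate oxygen is triflated (regiodefined enol triflate formation through a dianion).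

Step 4
Reactants: 6 methyl (5S)-10-methylidene-1-oxo-6-(trifluoromethanesulfonyloxy)spiro[4.5]dec-6-ene-2-carboxylate
Product: 7 (5S)-10-methylidene-1-oxospiro[4.5]dec-6-en-6-yl trifluoromethanesulfonate
Conditions: LiCl, DMSO/H2O, 130 °C
Reagents that add atoms: none
Why: Krapcho dealkoxycarbonylation removes the spent ester (chloride demethylates the β-keto ester and the carboxylate loses CO2), while the enol triflate and the methylene, which cannot move into conjugation across the quaternary C5, are inert.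

Step 5
Reactants: 7 (5S)-10-methylidene-1-oxospiro[4.5]dec-6-en-6-yl trifluoromethanesulfonate
Product: 8 (5S,10S)-10-hydroxy-10-methyl-1-oxospiro[4.5]dec-6-en-6-yl trifluoromethanesulfonate
Conditions: Co(acac)2 (20 mol%), PhSiH3, O2 (1 atm), THF, 0 °C → rt
Reagents that add atoms: dioxygen, O=O
Why: Mukaiyama hydration (hydrogen-atom transfer from a cobalt hydride, then capture of the tertiary C10 radical by O2) touches only the electron-rich 1,1-disubstituted alkene under neutral conditions; with the flat C1 carbonyl pseudo-equatorial next to the triflate, the C4 methylene is pseudoaxial and oxygen should enter anti to it, on the C1 face, which sets C10.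

Step 6
Reactants: 8 (5S,10S)-10-hydroxy-10-methyl-1-oxospiro[4.5]dec-6-en-6-yl trifluoromethanesulfonate
Product: 9 (1R,5S,10S)-1,10-dihydroxy-10-methylspiro[4.5]dec-6-en-6-yl trifluoromethanesulfonate
Conditions: Me4NBH(OAc)3, MeCN/AcOH (1:1), −20 °C
Reagents that add atoms: none
Why: In this Evans–Saksena reduction the C10 alkoxyborohydride delivers hydride to the face of the C1 carbonyl on which C10 lies, so the new hydroxyl ends anti to C10 (1R); the temporary alcohol also removes the retro-aldol liability before the basic coupling and later steers the hydroboration.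

Step 7
Reactants: 9 (1R,5S,10S)-1,10-dihydroxy-10-methylspiro[4.5]dec-6-en-6-yl trifluoromethanesulfonate; 10 tert-butyldimethyl(prop-2-en-1-yloxy)silane
Product: 12 (1R,5S,10S)-6-[3-(TBSO)propyl]-10-methylspiro[4.5]dec-6-ene-1,10-diol, via B-alkyl-9-BBN adduct 11 (not isolated)
Conditions: 10, 9-BBN, THF, rt; then 9, PdCl2(dppf) (5 mol%), aq. K3PO4, DMF, 50 °C
Reagents that add atoms: none
Why: B-alkyl Suzuki–Miyaura coupling of the enol triflate with the 9-BBN adduct of the allyl ether installs the three-carbon chain at C6 with its oxygen already protected, and free hydroxyls are tolerated.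

Step 8
Reactants: 12 (1R,5S,10S)-6-[3-(TBSO)propyl]-10-methylspiro[4.5]dec-6-ene-1,10-diol
Product: 14 (1R,5S,6S,7S,10S)-6-[3-(TBSO)propyl]-10-methylspiro[4.5]decane-1,7,10-triol, via C7 alkylborane 13 (not isolated)
Conditions: BH3·SMe2 (excess), THF, 0 °C → rt; then aq. NaOH, H2O2, 0 °C
Reagents that add atoms: hydrogen peroxide, OO
Why: Hydroboration–oxidation puts boron on the less substituted C7 and hydrogen on C6 in a syn addition from the face anti to the pseudoaxial C1 arm, whose borylated oxygen lies over the alkene, so the chain ends cis to C1 (C6 set) and C7 gains the hydroxyl.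

Step 9
Reactants: 14 (1R,5S,6S,7S,10S)-6-[3-(TBSO)propyl]-10-methylspiro[4.5]decane-1,7,10-triol
Product: 15 (5R,6S,10S)-6-[3-(TBSO)propyl]-10-hydroxy-10-methylspiro[4.5]decane-1,7-dione
Conditions: Dess–Martin periodinane (2.5 equiv), NaHCO3, CH2Cl2, rt
Reagents that add atoms: none
Why: Buffered Dess–Martin oxidation converts both secondary alcohols into ketones without epimerising C6 and restores the C1 ketone needed for the side chain, while the tertiary alcohol cannot be oxidised.

Step 10
Reactants: 15 (5R,6S,10S)-6-[3-(TBSO)propyl]-10-hydroxy-10-methylspiro[4.5]decane-1,7-dione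
Product: 16 (5R,6S,10S)-6-[3-(TBSO)propyl]-7,10-dihydroxy-10-methyl-7-(prop-1-en-2-yl)spiro[4.5]decan-1-one (C7 epimers)
Conditions: CeCl3, isopropenylmagnesium bromide (2.3 equiv), THF, −78 °C; quenched cold with aq. NH4Cl
Reagents that add atoms: isopropenylmagnesium bromide, C=C(C)[Mg]Br
Why: The organocerium reagent adds 1,2 without enolising the ketone next to C6 and attacks only the C7 cyclohexanone, because the C1 cyclopentanone sits next to the quaternary spiro carbon and is the less electrophilic ring size; the C7 configuration is erased in the next step.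

Step 11
Reactants: 16 (5R,6S,10S)-6-[3-(TBSO)propyl]-7,10-dihydroxy-10-methyl-7-(prop-1-en-2-yl)spiro[4.5]decan-1-one
Product: 17 (2E)-2-{(5R,6R,10S)-6-[3-(TBSO)propyl]-10-hydroxy-10-methyl-1-oxospiro[4.5]decan-7-ylidene}propanal
Conditions: pyridinium chlorochromate (C5H5NH)[CrO3Cl], 4 Å molecular sieves, CH2Cl2, rt
Reagents that add atoms: pyridinium chlorochromate, [O-][Cr](=O)(=O)Cl.c1cc[nH+]cc1
Why: In this Babler–Dauben oxidative transposition the tertiary allylic chromate undergoes a [3,3] shift and the primary chromate is oxidised to the tetrasubstituted enal; the bulkier C6 arm should sit pseudo-equatorial in the chair-like shift, so the formyl group ends on the C8 side (E), which is also the less strained isomer.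

Step 12
Reactants: 17 (2E)-2-{(5R,6R,10S)-6-[3-(TBSO)propyl]-10-hydroxy-10-methyl-1-oxospiro[4.5]decan-7-ylidene}propanal
Product: 18 (5R,6R,10S)-6-[3-(TBSO)propyl]-10-hydroxy-7-[(2E)-1-hydroxypropan-2-ylidene]-10-methylspiro[4.5]decan-1-one
Conditions: NaBH4, CeCl3·7H2O, MeOH, −78 °C
Reagents that add atoms: none
Why: Luche reduction converts the enal 1,2 into the allylic alcohol at −78 °C far faster than the hindered C1 ketone reacts, which masks the aldehyde for the enolate and hydride steps that follow.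

Step 13
Reactants: 18 (5R,6R,10S)-6-[3-(TBSO)propyl]-10-hydroxy-7-[(2E)-1-hydroxypropan-2-ylidene]-10-methylspiro[4.5]decan-1-one
Product: 19 (5R,6R,10S)-6-[3-(TBSO)propyl]-7-[(2E)-1-(TBSO)propan-2-ylidene]-10-hydroxy-10-methylspiro[4.5]decan-1-one
Conditions: TBSCl, imidazole, DMF, 0 °C
Reagents that add atoms: tert-butyldimethylsilyl chloride, CC(C)(C)[Si](C)(C)Cl
Why: Standard silylation protects the only primary alcohol, and the tertiary alcohol does not react under these conditions.

Step 14
Reactants: 19 (5R,6R,10S)-6-[3-(TBSO)propyl]-7-[(2E)-1-(TBSO)propan-2-ylidene]-10-hydroxy-10-methylspiro[4.5]decan-1-one; 20 4-bromofuran-2(5H)-one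
Product: 23 4-{(5R,6R,10S)-6-[3-(TBSO)propyl]-7-[(2E)-1-(TBSO)propan-2-ylidene]-10-hydroxy-10-methyl-1-oxospiro[4.5]decan-2-yl}furan-2(5H)-one (C2 epimers interconvert), via bis-silylated enol ether 21 (not isolated), via coupled silyl ether 22 (not isolated)
Conditions: TMSOTf, Et3N, CH2Cl2, 0 °C; then 20, Pd2(dba)3 (5 mol%), P(t-Bu)3, Bu3SnF, PhMe, 80 °C; then citric acid, MeOH, rt
Reagents that add atoms: none
Why: Silylation gives the only possible enol silane (C2 is the sole enolisable position) and caps the tertiary alcohol, the fluoride-promoted palladium-catalysed α-alkenylation of the enol silane with the vinylogous acyl bromide forms the C2–C bond without strong base, and mild acid frees the C10 hydroxyl; the butenolide ring locks the geometry of the future trisubstituted alkene and C2 stays labile.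

Step 15
Reactants: 23 4-{(5R,6R,10S)-6-[3-(TBSO)propyl]-7-[(2E)-1-(TBSO)propan-2-ylidene]-10-hydroxy-10-methyl-1-oxospiro[4.5]decan-2-yl}furan-2(5H)-one
Product: 24 4-{(1R,2S,5S,6R,10S)-6-[3-(TBSO)propyl]-7-[(2E)-1-(TBSO)propan-2-ylidene]-1,10-dihydroxy-10-methylspiro[4.5]decan-2-yl}furan-2(5H)-one
Conditions: Me4NBH(OAc)3, MeCN/AcOH (1:1), −20 °C → rt
Reagents that add atoms: none
Why: The Evans–Saksena reduction again delivers hydride from the C10 oxygen to the same face of C1 (1R), and because the C2 epimers of this vinylogous β-keto ester interconvert through the enol, the epimer whose butenolide is anti to the incoming hydride should react preferentially (dynamic kinetic resolution) and give the cis-1,2 arrangement (2S).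

Step 16
Reactants: 24 4-{(1R,2S,5S,6R,10S)-6-[3-(TBSO)propyl]-7-[(2E)-1-(TBSO)propan-2-ylidene]-1,10-dihydroxy-10-methylspiro[4.5]decan-2-yl}furan-2(5H)-one
Product: 25 4-{(1R,2S,5S,6R,10S)-6-[3-(TBSO)propyl]-7-[(2E)-1-(TBSO)propan-2-ylidene]-1,10-dihydroxy-10-methylspiro[4.5]decan-2-yl}-2,5-dihydrofuran-2-ol (lactol anomers)
Conditions: i-Bu2AlH (4 equiv), CH2Cl2, −78 °C; H2O
Reagents that add atoms: none
Why: Partial lactone reduction with i-Bu2AlH at −78 °C stops at the lactol once the two hydroxyl protons are consumed, and the ring keeps the formyl carbon cis to the CH2O group; the crude lactol is used at once because acid would aromatise it to a furan.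

Step 17
Reactants: 26 2-methylprop-2-en-1-ol; 27 1-bromo-3-methylbut-2-ene
Product: 28 6-methyl-2-methylidenehept-5-en-1-ol
Conditions: n-BuLi (2.2 equiv), TMEDA, Et2O, 0 °C → rt; then 27, −78 °C → rt; H2O
Reagents that add atoms: none
Why: The dianion of methallyl alcohol (alkoxide plus allylic carbanion) is alkylated at carbon by the primary allylic bromide in an SN2 reaction.

Step 18
Reactants: 28 6-methyl-2-methylidenehept-5-en-1-ol
Product: 29 2-(bromomethyl)-6-methylhepta-1,5-diene
Conditions: PBr3, Et2O, 0 °C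
Reagents that add atoms: phosphorus tribromide, BrP(Br)Br
Why: PBr3 converts the primary allylic alcohol into the bromide, and direct and allylic substitution give the same product because the allyl unit is symmetric.

Step 19
Reactants: 29 2-(bromomethyl)-6-methylhepta-1,5-diene
Product: 30 diethyl (6-methyl-2-methylidenehept-5-en-1-yl)phosphonate
Conditions: P(OEt)3, neat, 120 °C
Reagents that add atoms: triethyl phosphite, CCOP(OCC)OCC
Why: The Michaelis–Arbuzov reaction of the allylic bromide with triethyl phosphite gives the phosphonate.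

Step 20
Reactants: 25 4-{(1R,2S,5S,6R,10S)-6-[3-(TBSO)propyl]-7-[(2E)-1-(TBSO)propan-2-ylidene]-1,10-dihydroxy-10-methylspiro[4.5]decan-2-yl}-2,5-dihydrofuran-2-ol; 30 diethyl (6-methyl-2-methylidenehept-5-en-1-yl)phosphonate
Product: 31 (2Z,4E)-2-{(1R,2S,5S,6R,10S)-6-[3-(TBSO)propyl]-7-[(2E)-1-(TBSO)propan-2-ylidene]-1,10-dihydroxy-10-methylspiro[4.5]decan-2-yl}-10-methyl-6-methylideneundeca-2,4,9-trien-1-ol
Conditions: 30 (5 equiv), n-BuLi, THF/DMPU, −78 °C; then 25, −78 °C → rt
Reagents that add atoms: none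
Why: In this Horner–Wadsworth–Emmons olefination the lactol opens under base to the (Z)-γ-hydroxy enal, the lithiated allylic phosphonate adds through its α-carbon and the adduct loses phosphate to give the (E)-alkene, which completes the triene and frees the primary allylic alcohol; excess anion is needed because three hydroxyls are deprotonated.

Step 21
Reactants: 31 (2Z,4E)-2-{(1R,2S,5S,6R,10S)-6-[3-(TBSO)propyl]-7-[(2E)-1-(TBSO)propan-2-ylidene]-1,10-dihydroxy-10-methylspiro[4.5]decan-2-yl}-10-methyl-6-methylideneundeca-2,4,9-trien-1-ol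
Product: 32 (2Z,4E)-2-{(1R,2S,5S,6R,10S)-6-[3-(TBSO)propyl]-7-[(2E)-1-(TBSO)propan-2-ylidene]-1,10-dihydroxy-10-methylspiro[4.5]decan-2-yl}-10-methyl-6-methylideneundeca-2,4,9-trien-1-yl acetate
Conditions: AcCl, 2,4,6-collidine, CH2Cl2, −78 °C
Reagents that add atoms: acetyl chloride, CC(Cl)=O
Why: Acetyl chloride with collidine at low temperature acylates the unhindered primary allylic alcohol selectively over the secondary alcohol next to the spiro centre and the tertiary alcohol.

Step 22
Reactants: 32 (2Z,4E)-2-{(1R,2S,5S,6R,10S)-6-[3-(TBSO)propyl]-7-[(2E)-1-(TBSO)propan-2-ylidene]-1,10-dihydroxy-10-methylspiro[4.5]decan-2-yl}-10-methyl-6-methylideneundeca-2,4,9-trien-1-yl acetate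
Product: 33 (2Z,4E)-2-{(1R,2S,5S,6R,10S)-1,10-dihydroxy-6-(3-hydroxypropyl)-7-[(2E)-1-hydroxypropan-2-ylidene]-10-methylspiro[4.5]decan-2-yl}-10-methyl-6-methylideneundeca-2,4,9-trien-1-yl acetate
Conditions: HF·pyridine, pyridine, THF, 0 °C → rt
Reagents that add atoms: none
Why: Buffered HF·pyridine cleaves both primary silyl ethers without touching the allylic acetate or the triene.

Step 23
Reactants: 33 (2Z,4E)-2-{(1R,2S,5S,6R,10S)-1,10-dihydroxy-6-(3-hydroxypropyl)-7-[(2E)-1-hydroxypropan-2-ylidene]-10-methylspiro[4.5]decan-2-yl}-10-methyl-6-methylideneundeca-2,4,9-trien-1-yl acetate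
Product: 34 (2Z,4E)-2-{(1R,2S,5S,6R,10S)-1,10-dihydroxy-6-(3-hydroxypropyl)-10-methyl-7-[(2E)-1-oxopropan-2-ylidene]spiro[4.5]decan-2-yl}-10-methyl-6-methylideneundeca-2,4,9-trien-1-yl acetate (target, CNP0204268.1)
Conditions: MnO2 (activated, excess), CH2Cl2, rt
Reagents that add atoms: none
Why: MnO2 oxidises only the primary allylic alcohol on the tetrasubstituted alkene to the enal with retention of alkene geometry, while the saturated primary, the secondary and the tertiary alcohols and the acetate are inert.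

Compound list
1 | methyl 2-oxocyclopentane-1-carboxylate | COC(=O)C1CCCC1=O | starting material
2 | hex-5-ynoic acid | C#CCCCC(=O)O | starting material
3 | 1-(1H-imidazol-1-yl)hex-5-yn-1-one | C#CCCCC(=O)n1ccnc1 | intermediate
4 | methyl 3-(hex-5-ynoyl)-2-oxocyclopentane-1-carboxylate (both stereocentres labile) | COC(=O)C1CCC(C(=O)CCCC#C)C1=O | intermediate
5 | methyl (5S)-10-methylidene-1,6-dioxospiro[4.5]decane-2-carboxylate (C2 labile) | COC(=O)C1CC[C@]2(C(=O)CCCC2=C)C1=O | intermediate
6 | methyl (5S)-10-methylidene-1-oxo-6-(trifluoromethanesulfonyloxy)spiro[4.5]dec-6-ene-2-carboxylate (C2 labile) | COC(=O)C1CC[C@]2(C(OS(=O)(=O)C(F)(F)F)=CCCC2=C)C1=O | intermediate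
7 | (5S)-10-methylidene-1-oxospiro[4.5]dec-6-en-6-yl trifluoromethanesulfonate | C1CC[C@]2(C(OS(=O)(=O)C(F)(F)F)=CCCC2=C)C1=O | intermediate
8 | (5S,10S)-10-hydroxy-10-methyl-1-oxospiro[4.5]dec-6-en-6-yl trifluoromethanesulfonate | C1CC[C@]2(C(OS(=O)(=O)C(F)(F)F)=CCC[C@]2(C)O)C1=O | intermediate
9 | (1R,5S,10S)-1,10-dihydroxy-10-methylspiro[4.5]dec-6-en-6-yl trifluoromethanesulfonate | C1CC[C@]2(C(OS(=O)(=O)C(F)(F)F)=CCC[C@]2(C)O)[C@@H]1O | intermediate
10 | tert-butyldimethyl(prop-2-en-1-yloxy)silane | C=CCO[Si](C)(C)C(C)(C)C | starting material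
11 | 9-[3-(tert-butyldimethylsilyloxy)propyl]-9-borabicyclo[3.3.1]nonane | CC(C)(C)[Si](C)(C)OCCCB1C2CCCC1CCC2 | intermediate
12 | (1R,5S,10S)-6-[3-(tert-butyldimethylsilyloxy)propyl]-10-methylspiro[4.5]dec-6-ene-1,10-diol | C1CC[C@]2(C(CCCO[Si](C)(C)C(C)(C)C)=CCC[C@]2(C)O)[C@@H]1O | intermediate
13 | C7 alkylborane of 12 (boron cis to H-6; both hydroxyls as boryl ethers) | C1CC[C@]2([C@H](CCCO[Si](C)(C)C(C)(C)C)[C@@H](B)CC[C@]2(C)OB)[C@@H]1OB | intermediate
14 | (1R,5S,6S,7S,10S)-6-[3-(tert-butyldimethylsilyloxy)propyl]-10-methylspiro[4.5]decane-1,7,10-triol | C1CC[C@]2([C@H](CCCO[Si](C)(C)C(C)(C)C)[C@@H](O)CC[C@]2(C)O)[C@@H]1O | intermediate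
15 | (5R,6S,10S)-6-[3-(tert-butyldimethylsilyloxy)propyl]-10-hydroxy-10-methylspiro[4.5]decane-1,7-dione | C1CC[C@]2([C@H](CCCO[Si](C)(C)C(C)(C)C)C(=O)CC[C@]2(C)O)C1=O | intermediate
16 | (5R,6S,10S)-6-[3-(tert-butyldimethylsilyloxy)propyl]-7,10-dihydroxy-10-methyl-7-(prop-1-en-2-yl)spiro[4.5]decan-1-one (C7 epimers) | C1CC[C@]2([C@H](CCCO[Si](C)(C)C(C)(C)C)C(O)(C(C)=C)CC[C@]2(C)O)C1=O | intermediate
17 | (2E)-2-{(5R,6R,10S)-6-[3-(tert-butyldimethylsilyloxy)propyl]-10-hydroxy-10-methyl-1-oxospiro[4.5]decan-7-ylidene}propanal | C1CC[C@]2([C@H](CCCO[Si](C)(C)C(C)(C)C)/C(=C(\C)C=O)CC[C@]2(C)O)C1=O | intermediate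
18 | (5R,6R,10S)-6-[3-(tert-butyldimethylsilyloxy)propyl]-10-hydroxy-7-[(2E)-1-hydroxypropan-2-ylidene]-10-methylspiro[4.5]decan-1-one | C1CC[C@]2([C@H](CCCO[Si](C)(C)C(C)(C)C)/C(=C(\C)CO)CC[C@]2(C)O)C1=O | intermediate
19 | (5R,6R,10S)-6-[3-(tert-butyldimethylsilyloxy)propyl]-7-[(2E)-1-(tert-butyldimethylsilyloxy)propan-2-ylidene]-10-hydroxy-10-methylspiro[4.5]decan-1-one | C1CC[C@]2([C@H](CCCO[Si](C)(C)C(C)(C)C)/C(=C(\C)CO[Si](C)(C)C(C)(C)C)CC[C@]2(C)O)C1=O | intermediate
20 | 4-bromofuran-2(5H)-one | O=C1C=C(Br)CO1 | starting material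
21 | C1 trimethylsilyl enol ether and C10 trimethylsilyl ether of 19 | C=1CC[C@]2([C@H](CCCO[Si](C)(C)C(C)(C)C)/C(=C(\C)CO[Si](C)(C)C(C)(C)C)CC[C@]2(C)O[Si](C)(C)C)C=1O[Si](C)(C)C | intermediate
22 | C10 trimethylsilyl ether of 23 (C2 labile) | O=C1C=C(CO1)C3CC[C@]2([C@H](CCCO[Si](C)(C)C(C)(C)C)/C(=C(\C)CO[Si](C)(C)C(C)(C)C)CC[C@]2(C)O[Si](C)(C)C)C3=O | intermediate
23 | 4-{(5R,6R,10S)-6-[3-(tert-butyldimethylsilyloxy)propyl]-7-[(2E)-1-(tert-butyldimethylsilyloxy)propan-2-ylidene]-10-hydroxy-10-methyl-1-oxospiro[4.5]decan-2-yl}furan-2(5H)-one (C2 labile) | O=C1C=C(CO1)C3CC[C@]2([C@H](CCCO[Si](C)(C)C(C)(C)C)/C(=C(\C)CO[Si](C)(C)C(C)(C)C)CC[C@]2(C)O)C3=O | intermediate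
24 | 4-{(1R,2S,5S,6R,10S)-6-[3-(tert-butyldimethylsilyloxy)propyl]-7-[(2E)-1-(tert-butyldimethylsilyloxy)propan-2-ylidene]-1,10-dihydroxy-10-methylspiro[4.5]decan-2-yl}furan-2(5H)-one | O=C1C=C(CO1)[C@@H]3CC[C@]2([C@H](CCCO[Si](C)(C)C(C)(C)C)/C(=C(\C)CO[Si](C)(C)C(C)(C)C)CC[C@]2(C)O)[C@@H]3O | intermediate
25 | 4-{(1R,2S,5S,6R,10S)-6-[3-(tert-butyldimethylsilyloxy)propyl]-7-[(2E)-1-(tert-butyldimethylsilyloxy)propan-2-ylidene]-1,10-dihydroxy-10-methylspiro[4.5]decan-2-yl}-2,5-dihydrofuran-2-ol (anomers) | OC1C=C(CO1)[C@@H]3CC[C@]2([C@H](CCCO[Si](C)(C)C(C)(C)C)/C(=C(\C)CO[Si](C)(C)C(C)(C)C)CC[C@]2(C)O)[C@@H]3O | intermediate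
26 | 2-methylprop-2-en-1-ol | C=C(C)CO | starting material
27 | 1-bromo-3-methylbut-2-ene | CC(C)=CCBr | starting material
28 | 6-methyl-2-methylidenehept-5-en-1-ol | C=C(CO)CCC=C(C)C | intermediate
29 | 2-(bromomethyl)-6-methylhepta-1,5-diene | C=C(CBr)CCC=C(C)C | intermediate
30 | diethyl (6-methyl-2-methylidenehept-5-en-1-yl)phosphonate | CCOP(=O)(OCC)CC(=C)CCC=C(C)C | intermediate
31 | (2Z,4E)-2-{(1R,2S,5S,6R,10S)-6-[3-(tert-butyldimethylsilyloxy)propyl]-7-[(2E)-1-(tert-butyldimethylsilyloxy)propan-2-ylidene]-1,10-dihydroxy-10-methylspiro[4.5]decan-2-yl}-10-methyl-6-methylideneundeca-2,4,9-trien-1-ol | C=C(/C=C/C=C(\CO)[C@@H]1CC[C@]2([C@H](CCCO[Si](C)(C)C(C)(C)C)/C(=C(\C)CO[Si](C)(C)C(C)(C)C)CC[C@]2(C)O)[C@@H]1O)CCC=C(C)C | intermediate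
32 | acetate of 31 at the primary allylic hydroxyl | C=C(/C=C/C=C(\COC(C)=O)[C@@H]1CC[C@]2([C@H](CCCO[Si](C)(C)C(C)(C)C)/C(=C(\C)CO[Si](C)(C)C(C)(C)C)CC[C@]2(C)O)[C@@H]1O)CCC=C(C)C | intermediate
33 | (2Z,4E)-2-{(1R,2S,5S,6R,10S)-1,10-dihydroxy-6-(3-hydroxypropyl)-7-[(2E)-1-hydroxypropan-2-ylidene]-10-methylspiro[4.5]decan-2-yl}-10-methyl-6-methylideneundeca-2,4,9-trien-1-yl acetate | C=C(/C=C/C=C(\COC(C)=O)[C@@H]1CC[C@]2([C@H](CCCO)/C(=C(\C)CO)CC[C@]2(C)O)[C@@H]1O)CCC=C(C)C | intermediate
34 | (2Z,4E)-2-{(1R,2S,5S,6R,10S)-1,10-dihydroxy-6-(3-hydroxypropyl)-10-methyl-7-[(2E)-1-oxopropan-2-ylidene]spiro[4.5]decan-2-yl}-10-methyl-6-methylideneundeca-2,4,9-trien-1-yl acetate | C=C(/C=C/C=C(\COC(C)=O)[C@@H]1CC[C@]2([C@H](CCCO)/C(=C(\C)C=O)CC[C@]2(C)O)[C@@H]1O)CCC=C(C)C | target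

Total step count: 23 steps. Longest linear sequence: 20 steps (steps 1–16 and 20–23); steps 17–19 make the phosphonate in a side branch.

Steps most likely to fail

1. Step 2 (bears the label). The enantiofacial discrimination of the diketonate may be low, or the 6-exo closure may be slow and lose to O-cyclisation or to migration of the methylene into the ring. The fallback uses known chemistry and sets out from 4. Cyclisation with In(NTf2)3 (5 mol%) in toluene at 80 °C should give the racemic spiro diketone ester F1. The conditions of steps 3 and 4 then give the racemic enol triflate ester F2 and the racemic ketone triflate F3. F3 has a single, non-labile stereocentre and is resolved by preparative chromatography on a chiral stationary phase; its (5S) enantiomer is 7, where the route is rejoined.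

2. Step 14. Transfer of the hindered enol silane to palladium may be slow, so that protodesilylation back to 19 or decomposition of the bromobutenolide wins. The fallback replaces the enolate coupling by an sp2–sp2 coupling and sets out from 19. Dehydrogenation with IBX (DMSO, 70 °C) gives the cyclopentenone F4, and iodine with pyridine gives the α-iodo enone F5. Stille coupling (Pd2(dba)3, AsPh3, CuI, DMF) with 4-(tributylstannyl)furan-2(5H)-one F6, made from 20 and hexabutylditin with Pd(PPh3)4, gives the dienone F7. Conjugate reduction of the ring enone with [(Ph3P)CuH]6 returns to the route at 23.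

3. Step 5. Poor facial selectivity in the capture of the C10 radical, or a 1,2-acyl shift of this β-keto radical, would give the wrong or a mixed C10 configuration, on which both directed reductions (steps 6 and 15) depend. The fallback inverts the logic by adding a carbon nucleophile to a ketone, and sets out from 7. NaBH4 (MeOH, −78 °C) should reduce C1 from the face away from the triflate to give the alcohol F8, and TBSOTf with 2,6-lutidine gives the silyl ether F9. Ozonolysis (O3, CH2Cl2/MeOH, −78 °C, then Me2S) cleaves only the electron-rich methylene and gives the ketone F10. MeMgBr with CeCl3 at −78 °C should add anti to the now pseudoaxial, silyloxy-bearing C1 arm to give the tertiary alcohol F11 with the hydroxyl on the C1 face. HF·pyridine then returns to the route at 9.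

Further compounds
F1 | step 2 | racemic methyl 10-methylidene-1,6-dioxospiro[4.5]decane-2-carboxylate | COC(=O)C1CCC2(C(=O)CCCC2=C)C1=O
F2 | step 2 | racemic methyl 10-methylidene-1-oxo-6-(trifluoromethanesulfonyloxy)spiro[4.5]dec-6-ene-2-carboxylate | COC(=O)C1CCC2(C(OS(=O)(=O)C(F)(F)F)=CCCC2=C)C1=O
F3 | step 2 | racemic 10-methylidene-1-oxospiro[4.5]dec-6-en-6-yl trifluoromethanesulfonate | C1CCC2(C(OS(=O)(=O)C(F)(F)F)=CCCC2=C)C1=O
F4 | step 14 | (5R,6R,10S)-6-[3-(tert-butyldimethylsilyloxy)propyl]-7-[(2E)-1-(tert-butyldimethylsilyloxy)propan-2-ylidene]-10-hydroxy-10-methylspiro[4.5]dec-2-en-1-one | C1=CC[C@]2([C@H](CCCO[Si](C)(C)C(C)(C)C)/C(=C(\C)CO[Si](C)(C)C(C)(C)C)CC[C@]2(C)O)C1=O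
F5 | step 14 | 2-iodo derivative of F4 | IC1=CC[C@]2([C@H](CCCO[Si](C)(C)C(C)(C)C)/C(=C(\C)CO[Si](C)(C)C(C)(C)C)CC[C@]2(C)O)C1=O
F6 | step 14 | 4-(tributylstannyl)furan-2(5H)-one | CCCC[Sn](CCCC)(CCCC)C1=CC(=O)OC1
F7 | step 14 | 4-{(5R,6R,10S)-6-[3-(tert-butyldimethylsilyloxy)propyl]-7-[(2E)-1-(tert-butyldimethylsilyloxy)propan-2-ylidene]-10-hydroxy-10-methyl-1-oxospiro[4.5]dec-2-en-2-yl}furan-2(5H)-one | O=C1C=C(CO1)C3=CC[C@]2([C@H](CCCO[Si](C)(C)C(C)(C)C)/C(=C(\C)CO[Si](C)(C)C(C)(C)C)CC[C@]2(C)O)C3=O
F8 | step 5 | (1R,5R)-1-hydroxy-10-methylidenespiro[4.5]dec-6-en-6-yl trifluoromethanesulfonate | C1CC[C@]2(C(OS(=O)(=O)C(F)(F)F)=CCCC2=C)[C@@H]1O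
F9 | step 5 | (1R,5R)-1-(tert-butyldimethylsilyloxy)-10-methylidenespiro[4.5]dec-6-en-6-yl trifluoromethanesulfonate | C1CC[C@]2(C(OS(=O)(=O)C(F)(F)F)=CCCC2=C)[C@@H]1O[Si](C)(C)C(C)(C)C
F10 | step 5 | (1R,5R)-1-(tert-butyldimethylsilyloxy)-10-oxospiro[4.5]dec-6-en-6-yl trifluoromethanesulfonate | C1CC[C@]2(C(OS(=O)(=O)C(F)(F)F)=CCCC2=O)[C@@H]1O[Si](C)(C)C(C)(C)C
F11 | step 5 | (1R,5S,10S)-1-(tert-butyldimethylsilyloxy)-10-hydroxy-10-methylspiro[4.5]dec-6-en-6-yl trifluoromethanesulfonate | C1CC[C@]2(C(OS(=O)(=O)C(F)(F)F)=CCC[C@]2(C)O)[C@@H]1O[Si](C)(C)C(C)(C)C
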